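## Retrosynthetic overview

1. The 2,5-dihydrofuran, the only ring, is closed in the last step the way the natural ring is thought to arise: the tertiary hydroxyl of a (Z)-γ-hydroxy-enone side chain adds to the ketone and water is lost into conjugation with the neighbouring aldehyde. Here this runs as one cascade that also frees both aldehydes, the methyl ketone and the acid.
2. Until then the 2-acylglutaraldehyde core is carried as a 1-benzyl-3-acyl-1,4-dihydropyridine, so the pyridine ring of nicotinic acid supplies the five carbons between the two aldehydes.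
3. The bond between the two stereocentres, and both configurations, come from an isothiourea-catalysed addition of the ammonium dienolate of a 4-nitrophenyl 3-methylidenehexanoate to C4 of the 3-acylpyridinium salt.
4. Pyridinium salt: nicotinoyl chloride plus silylated 2-methylbut-3-yn-2-ol (acyl Sonogashira), Lindlar reduction, N-benzylation. Acid part: chloro-ketal Grignard reagent plus diketene.
5. Ring order: the dihydropyridine is a temporary carrier that is hydrolysed away; the dihydrofuran is formed last.

Assumption: the exocyclic push–pull alkene of the target equilibrates under the acidic conditions of the last step to the E isomer shown (branched carbon cis to the ring oxygen, formyl cis to the ring CH).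

## Route

Step 1
Reactants: 1 2-(3-chloropropyl)-2-methyl-1,3-dioxolane; 2 diketene (4-methylideneoxetan-2-one)
Product: 4 3-methylidene-6-(2-methyl-1,3-dioxolan-2-yl)hexanoic acid, via Grignard reagent 3 (not isolated)
Conditions: Mg, THF, reflux; then 2, NiCl2 (5 mol%), THF, −20 °C to rt; cold aq. citric acid to pH 4
Reagents that add atoms: none
Why: Magnesium inserts into the primary chloride to give 3, and with NiCl2 the Grignard reagent cleaves the vinyl–oxygen bond of diketene (nickel-catalysed cross-coupling-type ring opening of diketene by Grignard reagents) instead of attacking the lactone carbonyl, so the 3-methylidene acid is obtained directly with the 1,1-disubstituted alkene in place and no stereocentre is formed.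

Step 2
Reactants: 4 3-methylidene-6-(2-methyl-1,3-dioxolan-2-yl)hexanoic acid; 5 4-nitrophenol
Product: 6 4-nitrophenyl 3-methylidene-6-(2-methyl-1,3-dioxolan-2-yl)hexanoate
Conditions: EDC·HCl (1.2 equiv), CH2Cl2, 0 °C to rt
Reagents that add atoms: none
Why: Carbodiimide (Steglich-type) esterification without DMAP gives the activated aryl ester needed for isothiourea acyl transfer with aryloxide turnover, while avoiding base-induced migration of the β,γ-alkene into conjugation.

Step 3
Reactants: 7 pyridine-3-carbonyl chloride hydrochloride (nicotinoyl chloride hydrochloride); 8 trimethyl[(2-methylbut-3-yn-2-yl)oxy]silane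
Product: 9 4-methyl-1-(pyridin-3-yl)-4-[(trimethylsilyl)oxy]pent-2-yn-1-one
Conditions: PdCl2(PPh3)2 (2 mol%), CuI (4 mol%), Et3N (3 equiv), THF, rt
Reagents that add atoms: none
Why: Acyl Sonogashira coupling of the aroyl chloride with the terminal alkyne gives the ynone in one step, the extra Et3N freeing the pyridine base and the hindered tertiary silyl ether staying inert.

Step 4
Reactants: 9 4-methyl-1-(pyridin-3-yl)-4-[(trimethylsilyl)oxy]pent-2-yn-1-one
Product: 10 (2Z)-4-methyl-1-(pyridin-3-yl)-4-[(trimethylsilyl)oxy]pent-2-en-1-one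
Conditions: H2 (1 atm), Pd/CaCO3 poisoned with Pb(OAc)2, quinoline, EtOAc, 0 °C, dark
Reagents that add atoms: none
Why: Lindlar semihydrogenation adds H2 syn across the alkyne and so sets the (Z)-enone geometry needed for the later ring closure, and the silyl ether stops the γ-oxygen from closing early so that the 3-acyl group can still activate the pyridine ring.

Step 5
Reactants: 10 (2Z)-4-methyl-1-(pyridin-3-yl)-4-[(trimethylsilyl)oxy]pent-2-en-1-one; 11 benzyl bromide
Product: 12 1-benzyl-3-{(2Z)-4-methyl-4-[(trimethylsilyl)oxy]pent-2-enoyl}pyridin-1-ium bromide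
Conditions: MeCN, 40 °C, dark; precipitation with Et2O
Reagents that add atoms: none
Why: Menshutkin N-benzylation gives the 3-acylpyridinium salt (an NAD+-type electrophile) whose C4 becomes the methine next to the acid-bearing stereocentre and whose C2 and C6 are the two masked aldehyde carbons.

Step 6
Reactants: 6 4-nitrophenyl 3-methylidene-6-(2-methyl-1,3-dioxolan-2-yl)hexanoate; 12 1-benzyl-3-{(2Z)-4-methyl-4-[(trimethylsilyl)oxy]pent-2-enoyl}pyridin-1-ium bromide
Product: 13 4-nitrophenyl (2R)-2-[(4S)-1-benzyl-3-{(2Z)-4-methyl-4-[(trimethylsilyl)oxy]pent-2-enoyl}-1,4-dihydropyridin-4-yl]-3-methylidene-6-(2-methyl-1,3-dioxolan-2-yl)hexanoate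
Conditions: (R)-BTM [(2R)-2-phenyl-2,3-dihydroimidazo[2,1-b][1,3]benzothiazole] (10 mol%), 1,4-diazabicyclo[2.2.2]octane (1.5 equiv), toluene, 0 °C to rt
Reagents that add atoms: none
Why: Proposed new method: acyl transfer from 6 to the isothiourea gives an acyl isothiouronium that 1,4-diazabicyclo[2.2.2]octane deprotonates to the (Z)-C(1)-ammonium dienolate, which attacks through its α-carbon, on the face opposite the catalyst phenyl group (setting the 2R centre of 13), C4 of the pyridinium ion with the 3-acyl oxygen turned toward the cationic acyl isothiouronium, the closed topicity that gives anti products in isothiourea Michael addition–lactonisations (setting the 4S centre), and 4-nitrophenoxide then releases the catalyst; the closest known reactions are the isothiourea-catalysed enantioselective additions of aryl-ester-derived ammonium enolates to 3-cyano- and 3-sulfonyl-1-benzylpyridinium salts giving 1,4-dihydropyridines and the α-selective isothiourea functionalisation of 3-alkenoic acids.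

Step 7
Reactants: 13 4-nitrophenyl (2R)-2-[(4S)-1-benzyl-3-{(2Z)-4-methyl-4-[(trimethylsilyl)oxy]pent-2-enoyl}-1,4-dihydropyridin-4-yl]-3-methylidene-6-(2-methyl-1,3-dioxolan-2-yl)hexanoate
Product: 16 (2R,3S,4E)-4-(5,5-dimethylfuran-2(5H)-ylidene)-5-oxo-2-(6-oxohept-1-en-2-yl)-3-(2-oxoethyl)pentanoic acid (the target), via dihydropyridine acid 14 (not isolated), via hydroxymethylene ketone 15 (not isolated)
Conditions: LiOH (2.5 equiv), THF/H2O 3:1, 0 °C; then 2 M aq. HCl to pH 1, 35 °C
Reagents that add atoms: water, O; lithium hydroxide, [Li+].[OH-]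
Why: Proposed new method: hydroxide first cleaves the activated aryl ester (14), then aqueous acid removes the silyl and dioxolane groups and protonates the dihydropyridine enamine so that water opens the ring and hydrolyses the N-benzyl enaminone to the 2-acylglutaraldehyde (15), whose tertiary hydroxyl, held cis by the (Z)-alkene, adds to the enone carbonyl (5-exo-trig hemiketalisation) and loses water toward the formyl-bearing carbon to give the vinylogous ester, the exocyclic alkene settling as the E isomer under thermodynamic control and both stereocentres staying untouched; the closest known reactions are acid hydrolysis of 1-alkyl-1,4-dihydropyridines and enaminones to 1,5- and 1,3-dicarbonyl compounds and the cyclodehydration of cis-γ-hydroxy enones to furans and 2-ylidene-2,5-dihydrofurans.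

## Compound list

1 | 2-(3-chloropropyl)-2-methyl-1,3-dioxolane | CC1(CCCCl)OCCO1 | starting material
2 | diketene (4-methylideneoxetan-2-one) | C=C1CC(=O)O1 | starting material
3 | [3-(2-methyl-1,3-dioxolan-2-yl)propyl]magnesium chloride | CC1(CCC[Mg]Cl)OCCO1 | intermediate
4 | 3-methylidene-6-(2-methyl-1,3-dioxolan-2-yl)hexanoic acid | C=C(CCCC1(C)OCCO1)CC(=O)O | intermediate
5 | 4-nitrophenol | Oc1ccc(cc1)[N+](=O)[O-] | starting material
6 | 4-nitrophenyl 3-methylidene-6-(2-methyl-1,3-dioxolan-2-yl)hexanoate | C=C(CCCC1(C)OCCO1)CC(=O)Oc2ccc(cc2)[N+](=O)[O-] | intermediate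
7 | pyridine-3-carbonyl chloride hydrochloride | O=C(Cl)c1cccnc1.Cl | starting material
8 | trimethyl[(2-methylbut-3-yn-2-yl)oxy]silane | C#CC(C)(C)O[Si](C)(C)C | starting material
9 | 4-methyl-1-(pyridin-3-yl)-4-[(trimethylsilyl)oxy]pent-2-yn-1-one | O=C(C#CC(C)(C)O[Si](C)(C)C)c1cccnc1 | intermediate
10 | (2Z)-4-methyl-1-(pyridin-3-yl)-4-[(trimethylsilyl)oxy]pent-2-en-1-one | O=C(/C=C\C(C)(C)O[Si](C)(C)C)c1cccnc1 | intermediate
11 | benzyl bromide | BrCc1ccccc1 | starting material
12 | 1-benzyl-3-{(2Z)-4-methyl-4-[(trimethylsilyl)oxy]pent-2-enoyl}pyridin-1-ium bromide | O=C(/C=C\C(C)(C)O[Si](C)(C)C)c1ccc[n+](Cc2ccccc2)c1.[Br-] | intermediate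
13 | 4-nitrophenyl (2R)-2-[(4S)-1-benzyl-3-{(2Z)-4-methyl-4-[(trimethylsilyl)oxy]pent-2-enoyl}-1,4-dihydropyridin-4-yl]-3-methylidene-6-(2-methyl-1,3-dioxolan-2-yl)hexanoate | C=C(CCCC1(C)OCCO1)[C@H](C(=O)Oc2ccc(cc2)[N+](=O)[O-])[C@@H]3C=CN(Cc4ccccc4)C=C3C(=O)/C=C\C(C)(C)O[Si](C)(C)C | intermediate
14 | (2R)-2-[(4S)-1-benzyl-3-{(2Z)-4-methyl-4-[(trimethylsilyl)oxy]pent-2-enoyl}-1,4-dihydropyridin-4-yl]-3-methylidene-6-(2-methyl-1,3-dioxolan-2-yl)hexanoic acid | C=C(CCCC1(C)OCCO1)[C@H](C(=O)O)[C@@H]2C=CN(Cc3ccccc3)C=C2C(=O)/C=C\C(C)(C)O[Si](C)(C)C | intermediate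
15 | (2R,3S,6Z)-8-hydroxy-4-(hydroxymethylidene)-8-methyl-5-oxo-2-(6-oxohept-1-en-2-yl)-3-(2-oxoethyl)non-6-enoic acid (enol form of the 2-acylglutaraldehyde) | C=C(CCCC(C)=O)[C@H](C(=O)O)[C@H](CC=O)C(=CO)C(=O)/C=C\C(C)(C)O | intermediate
16 | (2R,3S,4E)-4-(5,5-dimethylfuran-2(5H)-ylidene)-5-oxo-2-(6-oxohept-1-en-2-yl)-3-(2-oxoethyl)pentanoic acid | C=C(CCCC(C)=O)[C@H](C(=O)O)[C@H](CC=O)/C(C=O)=C1/C=CC(C)(C)O1 | target

## Step count and risks

Total steps: 7. Longest linear sequence: 5 steps (steps 3 to 7, from 7 and 8); the other branch is steps 1, 2, 6, 7.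

**Step 6** is the most likely to fail. The 3-acyl pyridinium and the alkenyl-substituted enolate are both outside the reported scope, attack at C6 or C2 of the ring can compete, and the relative configuration of the two new centres rests on a transition-state analogy, not on a measured result. Fallback, setting out from 4 (with 12) and coming back at 14: replace catalyst control by auxiliary control. Acid 4 is converted (pivaloyl chloride, Et3N; then the lithium salt of (4R)-4-benzyl-1,3-oxazolidin-2-one) into the imide (4R)-4-benzyl-3-[3-methylidene-6-(2-methyl-1,3-dioxolan-2-yl)hexanoyl]-1,3-oxazolidin-2-one F1. Its chelated (Z)-sodium enolate (NaN(SiMe3)2, THF, −78 °C) is added to 12 in the manner of Wenkert enolate additions to 3-acylpyridinium salts, the auxiliary fixing the 2R centre. The epimers at the ring carbon of the resulting imide (4R)-4-benzyl-3-[(2R)-2-[(4S)-1-benzyl-3-{(2Z)-4-methyl-4-[(trimethylsilyl)oxy]pent-2-enoyl}-1,4-dihydropyridin-4-yl]-3-methylidene-6-(2-methyl-1,3-dioxolan-2-yl)hexanoyl]-1,3-oxazolidin-2-one F2 are separated by chromatography. LiOH/H2O2 then removes the auxiliary and gives 14, which enters the acid stage of step 7.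

**Step 7** is next. The enaminone may hydrolyse slowly, and at pH 1 the transient iminium ion or the freed aldehyde can cyclise onto the 1,1-disubstituted alkene (aza-Prins or Prins). Fallback, setting out from 13 and coming back at 16: close the ring first under anhydrous conditions. TMSOTf (2,6-di-tert-butylpyridine, CH2Cl2, −78 °C) silylates the vinylogous amide oxygen, the silyl ether oxygen closes onto the activated carbonyl carbon and hexamethyldisiloxane is lost (silyl-transfer acetalisation logic). This gives the iminium salt (3E,4S)-1-benzyl-3-(5,5-dimethylfuran-2(5H)-ylidene)-4-[(2R)-3-methylidene-6-(2-methyl-1,3-dioxolan-2-yl)-1-(4-nitrophenoxy)-1-oxohexan-2-yl]-3,4-dihydropyridin-1-ium trifluoromethanesulfonate F3, with the dihydrofuran already in place. LiOH in aqueous THF then opens the iminium ring at the carbon next to nitrogen and cleaves the aryl ester, and a pH 3 citrate buffer at 35 °C finishes enamine and ketal hydrolysis to 16 under much weaker acid.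

**Step 4** (with knock-on to step 5) is third. The silyloxy (Z)-enone can over-reduce or isomerise to the E isomer, which cannot cyclise. Fallback, setting out from 7 and coming back at 16: lock the cis geometry in a ring. Coupling 7 with unprotected 2-methylbut-3-yn-2-ol under the step 3 conditions gives 4-hydroxy-4-methyl-1-(pyridin-3-yl)pent-2-yn-1-one F4. Lindlar reduction then lets the (Z)-hydroxy-enone close at once, by the same hydroxyl-onto-ketone addition, to the lactol 5,5-dimethyl-2-(pyridin-3-yl)-2,5-dihydrofuran-2-ol F5. Benzylation gives 1-benzyl-3-(2-hydroxy-5,5-dimethyl-2,5-dihydrofuran-2-yl)pyridin-1-ium bromide F6. Under the step 6 conditions its ring-chain tautomer, the open 3-acylpyridinium, reacts with 6 to give 4-nitrophenyl (2R)-2-[(4S)-1-benzyl-3-[(2Z)-4-hydroxy-4-methylpent-2-enoyl]-1,4-dihydropyridin-4-yl]-3-methylidene-6-(2-methyl-1,3-dioxolan-2-yl)hexanoate F7, and the step 7 conditions convert this into 16.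

## Further compounds

F1 | step 6 | (4R)-4-benzyl-3-[3-methylidene-6-(2-methyl-1,3-dioxolan-2-yl)hexanoyl]-1,3-oxazolidin-2-one | C=C(CCCC1(C)OCCO1)CC(=O)N2[C@H](Cc3ccccc3)COC2=O
F2 | step 6 | (4R)-4-benzyl-3-[(2R)-2-[(4S)-1-benzyl-3-{(2Z)-4-methyl-4-[(trimethylsilyl)oxy]pent-2-enoyl}-1,4-dihydropyridin-4-yl]-3-methylidene-6-(2-methyl-1,3-dioxolan-2-yl)hexanoyl]-1,3-oxazolidin-2-one | C=C(CCCC1(C)OCCO1)[C@H](C(=O)N2[C@H](Cc3ccccc3)COC2=O)[C@@H]4C=CN(Cc5ccccc5)C=C4C(=O)/C=C\C(C)(C)O[Si](C)(C)C
F3 | step 7 | (3E,4S)-1-benzyl-3-(5,5-dimethylfuran-2(5H)-ylidene)-4-[(2R)-3-methylidene-6-(2-methyl-1,3-dioxolan-2-yl)-1-(4-nitrophenoxy)-1-oxohexan-2-yl]-3,4-dihydropyridin-1-ium trifluoromethanesulfonate | C=C(CCCC1(C)OCCO1)[C@H](C(=O)Oc2ccc(cc2)[N+](=O)[O-])[C@@H]3C=C[N+](Cc4ccccc4)=C/C3=C5\C=CC(C)(C)O5.[O-]S(=O)(=O)C(F)(F)F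
F4 | step 4 | 4-hydroxy-4-methyl-1-(pyridin-3-yl)pent-2-yn-1-one | CC(C)(O)C#CC(=O)c1cccnc1
F5 | step 4 | 5,5-dimethyl-2-(pyridin-3-yl)-2,5-dihydrofuran-2-ol | CC1(C)C=CC(O)(O1)c2cccnc2
F6 | step 4 | 1-benzyl-3-(2-hydroxy-5,5-dimethyl-2,5-dihydrofuran-2-yl)pyridin-1-ium bromide | CC1(C)C=CC(O)(O1)c2ccc[n+](Cc3ccccc3)c2.[Br-]
F7 | step 4 | 4-nitrophenyl (2R)-2-[(4S)-1-benzyl-3-[(2Z)-4-hydroxy-4-methylpent-2-enoyl]-1,4-dihydropyridin-4-yl]-3-methylidene-6-(2-methyl-1,3-dioxolan-2-yl)hexanoate | C=C(CCCC1(C)OCCO1)[C@H](C(=O)Oc2ccc(cc2)[N+](=O)[O-])[C@@H]3C=CN(Cc4ccccc4)C=C3C(=O)/C=C\C(C)(C)O
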